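**Plan** (ring atoms numbered as in a 2(5H)-furanone: O1, C2 carbonyl, C3 methyl-bearing, C4 chain-bearing, C5 methylene)
1. The ring C3=C4 double bond is cut into two ketone carbonyls: C3 becomes the keto carbon of a pyruvate ester and C4 the keto carbon of a 2-oxoalkyl ester. The O1–C2 ester link holds these two electrophilic carbons 1,4 to each other, so one reductive carbonyl–carbonyl (McMurry) coupling can form the lactone ring and its tetrasubstituted alkene together, with loss of both helper oxygens.
2. The C5–O1 bond is cut next (bromomethyl ketone + sodium pyruvate), and the bromomethyl ketone is traced back to the terminal alkene of (S)-octadec-17-en-2-yl acetate.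
3. The C18 chain is cut at C3–C4 (epoxide opening) and C7–C8 (sp3–sp3 Grignard coupling), giving (S)-2-methyloxirane, 1-bromo-4-chlorobutane and 11-bromoundec-1-ene.
4. Forward order: the chain is joined first (two copper-catalysed Grignard steps), the acetate is installed, the alkene is turned into the bromomethyl ketone, pyruvate is attached, and the only ring is closed last.
5. Stereochemistry: the single (S) center is bought in (S)-2-methyloxirane, is never a reacting center, and needs no later correction.

Key step: step 7

Remark on the chemistry: compound 13 is drawn formally as a TiCl2 diolate; on the reducing titanium surface its exact ligand set is not defined.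

**Step 1**
Reactants: 1 11-bromoundec-1-ene; 2 1-bromo-4-chlorobutane
Product: 4 15-chloropentadec-1-ene, via undec-10-enylmagnesium bromide 3 (not isolated)
Conditions: Mg, THF, rt to 40 °C; then 2 (1.5 equiv), Li2CuCl4 (3 mol %), THF, −10 °C to rt
Reagents that add atoms: none
Why: Copper-catalysed sp3–sp3 cross-coupling of a primary Grignard reagent with a primary alkyl bromide (Kochi coupling) should occur at the C–Br bond of 2 much faster than at its C–Cl bond, so the chloride is kept as the handle for the next Grignard reagent.

**Step 2**
Reactants: 4 15-chloropentadec-1-ene; 5 (S)-2-methyloxirane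
Product: 7 (S)-octadec-17-en-2-ol, via pentadec-14-enylmagnesium chloride 6 (not isolated)
Conditions: Mg, I2 (cat.), THF, reflux; then CuI (10 mol %), 5, THF, −30 to 0 °C; dilute aq. HCl work-up
Reagents that add atoms: none
Why: Copper-catalysed ring opening of a terminal epoxide by a primary Grignard reagent is an SN2 attack at the unsubstituted CH2 carbon, so the C–O stereocenter of 5 is not touched and is carried into 7 as (S).

**Step 3**
Reactants: 7 (S)-octadec-17-en-2-ol
Product: 8 (S)-octadec-17-en-2-yl acetate
Conditions: Ac2O, pyridine, DMAP (cat.), CH2Cl2, rt
Reagents that add atoms: acetic anhydride, CC(=O)OC(C)=O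
Why: DMAP-catalysed O-acylation of a secondary alcohol goes with retention at the (S) carbinol carbon, installs the acetate of the target and masks the alcohol against the oxidation in step 5.

**Step 4**
Reactants: 8 (S)-octadec-17-en-2-yl acetate
Product: 9 (2S)-18-bromo-17-hydroxyoctadecan-2-yl acetate
Conditions: NBS, aqueous acetone, 0 °C to rt, dark
Reagents that add atoms: N-bromosuccinimide, O=C1CCC(=O)N1Br; water, O
Why: Bromohydrin formation from a terminal alkene: the bromonium ion should be opened by water at the more substituted carbon (Markovnikov), placing OH at C17 and Br at C18; the new C17 center is expected as both epimers and is erased in step 5.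

**Step 5**
Reactants: 9 (2S)-18-bromo-17-hydroxyoctadecan-2-yl acetate
Product: 10 (S)-18-bromo-17-oxooctadecan-2-yl acetate
Conditions: Dess–Martin periodinane, CH2Cl2, rt
Reagents that add atoms: none
Why: Dess–Martin oxidation of the secondary alcohol to the ketone runs under neutral, non-basic conditions that should leave the primary bromide, the acetate and the (S) center untouched.

**Step 6**
Reactants: 10 (S)-18-bromo-17-oxooctadecan-2-yl acetate; 11 sodium pyruvate
Product: 12 (S)-17-acetoxy-2-oxooctadecyl 2-oxopropanoate
Conditions: 11 (1.5 equiv), Bu4NI (cat.), DMF, rt
Reagents that add atoms: none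
Why: SN2 displacement of the activated alpha-bromo ketone by the pyruvate carboxylate in a dipolar aprotic solvent (carboxylate O-alkylation, as in phenacyl ester formation) forms the C5–O1 ester bond without strong base.

**Step 7**
Reactants: 12 (S)-17-acetoxy-2-oxooctadecyl 2-oxopropanoate
Product: 14 (S)-16-(4-methyl-5-oxo-2,5-dihydrofuran-3-yl)hexadecan-2-yl acetate, via titanium pinacolate 13 (not isolated)
Conditions: TiCl4 (6 equiv), Zn dust (12 equiv), pyridine, THF, reflux (reagent pre-formed); 12 added by syringe pump over about 12 h at high dilution; aq. K2CO3 work-up
Reagents that add atoms: none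
Why: Proposed new method: low-valent titanium should transfer an electron first to the easily reduced pyruvate keto group, and the titanium-bound ketyl (or the enediolate formed by a second electron) should add to the ketone carbonyl carbon held by the ester tether, giving the cis-fused titanium pinacolate 13, which at reflux is deoxygenated on titanium to the C3=C4 double bond; because the C3–O bond is alpha to the lactone carbonyl, electron transfer into the lactone followed by beta-elimination of the C4 titanoxide offers a second low-barrier path to the same alkene. The closest known reaction types are the intramolecular McMurry coupling of diketones to cycloalkenes and the cross-pinacol coupling of alpha-keto esters with simple ketones promoted by trivalent titanium. The five-membered lactone closes in a 5-exo-trig mode, C3 attacking the carbonyl carbon C4 whose C=O bond lies outside the new ring. No stereocenter is formed, since both coupled carbons end as sp2 centers, and the remote (S)-acetoxy center is not involved. The step needs selectivity for the two keto groups over the three ester carbonyls, no reductive loss of the alpha-acyloxy group from the alkyl ketone, and ring closure ahead of intermolecular pinacol dimerisation; the large gap in reduction potential between the pyruvate and the alkyl ketone, the 1,4 placement of the two keto carbons across the ester and slow addition at high dilution should secure these.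

**Compound list**
1 | 11-bromoundec-1-ene | C=CCCCCCCCCCBr | starting material
2 | 1-bromo-4-chlorobutane | ClCCCCBr | starting material
3 | undec-10-enylmagnesium bromide | C=CCCCCCCCCC[Mg]Br | intermediate
4 | 15-chloropentadec-1-ene | C=CCCCCCCCCCCCCCCl | intermediate
5 | (S)-2-methyloxirane | C[C@H]1CO1 | starting material
6 | pentadec-14-enylmagnesium chloride | C=CCCCCCCCCCCCCC[Mg]Cl | intermediate
7 | (S)-octadec-17-en-2-ol | C[C@H](O)CCCCCCCCCCCCCCC=C | intermediate
8 | (S)-octadec-17-en-2-yl acetate | CC(=O)O[C@@H](C)CCCCCCCCCCCCCCC=C | intermediate
9 | (2S)-18-bromo-17-hydroxyoctadecan-2-yl acetate (both C17 epimers) | CC(=O)O[C@@H](C)CCCCCCCCCCCCCCC(O)CBr | intermediate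
10 | (S)-18-bromo-17-oxooctadecan-2-yl acetate | CC(=O)O[C@@H](C)CCCCCCCCCCCCCCC(=O)CBr | intermediate
11 | sodium pyruvate (sodium 2-oxopropanoate) | CC(=O)C(=O)[O-].[Na+] | starting material
12 | (S)-17-acetoxy-2-oxooctadecyl 2-oxopropanoate | CC(=O)O[C@@H](C)CCCCCCCCCCCCCCC(=O)COC(=O)C(C)=O | intermediate
13 | titanium pinacolate: TiCl2 cis-3,4-diolate of the 3,4-dihydroxy-3-methyl-4-[(S)-15-acetoxyhexadecyl]-gamma-butyrolactone (cis at C3/C4, both ring-face isomers) | CC(=O)O[C@@H](C)CCCCCCCCCCCCCCC12COC(=O)C1(C)O[Ti](Cl)(Cl)O2 | intermediate
14 | (S)-16-(4-methyl-5-oxo-2,5-dihydrofuran-3-yl)hexadecan-2-yl acetate | CC(=O)O[C@@H](C)CCCCCCCCCCCCCCC1=C(C)C(=O)OC1 | target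

**Step count and risks**
Total steps: 7. Longest linear sequence: 7 steps (from 1).

Steps most likely to fail:

Step 7 (Proposed new method). The reductive coupling may stop at the pinacol stage without deoxygenation. The alkyl ketone may lose its acyloxy group by reductive cleavage of the C5–O1 bond. Intermolecular pinacol coupling or over-reduction of the conjugated lactone may also compete. The fallback uses known chemistry and forms the same C3=C4 bond by a polar olefination instead of a reductive coupling. It sets out from 10: O-alkylation of 2-(diethoxyphosphoryl)propanoic acid with 10 (Cs2CO3, DMF, rt) should give (S)-17-acetoxy-2-oxooctadecyl 2-(diethoxyphosphoryl)propanoate F1. Intramolecular Horner–Wadsworth–Emmons olefination of F1 (LiCl, DBU, MeCN, rt; Masamune–Roush conditions) should then close the ring and return to the route at 14.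

Step 6. The pyruvate may self-condense under the mildly basic conditions, the product may undergo intramolecular aldol closure through its pyruvate methyl group, and the alpha-keto ester may hydrate or degrade on purification. The fallback forms the ester by acylation of an alcohol instead of alkylation of a carboxylate. It sets out from 10: heating with sodium formate in aqueous ethanol should give (S)-17-acetoxy-2-oxooctadecyl formate F2, which is solvolysed in the same flask to (S)-18-hydroxy-17-oxooctadecan-2-yl acetate F3. Steglich esterification of F3 with pyruvic acid (DCC, DMAP cat., CH2Cl2, 0 °C) returns to the route at 12.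

Step 4. Water may open the bromonium ion at the terminal carbon, giving the regioisomeric bromohydrin, and dibromide formation may compete. The fallback sets the regiochemistry by SN2 opening of an epoxide with bromide instead of Markovnikov opening of a bromonium ion. It sets out from 8: epoxidation with mCPBA (CH2Cl2, 0 °C to rt) should give (2S)-16-(oxiran-2-yl)hexadecan-2-yl acetate F4 (both oxirane epimers). Opening of F4 with LiBr and AcOH in THF, with bromide attacking the unsubstituted oxirane carbon, returns to the route at 9.

**Further compounds**
F1 | step 7 | (S)-17-acetoxy-2-oxooctadecyl 2-(diethoxyphosphoryl)propanoate | CC(=O)O[C@@H](C)CCCCCCCCCCCCCCC(=O)COC(=O)C(C)P(=O)(OCC)OCC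
F2 | step 6 | (S)-17-acetoxy-2-oxooctadecyl formate | CC(=O)O[C@@H](C)CCCCCCCCCCCCCCC(=O)COC=O
F3 | step 6 | (S)-18-hydroxy-17-oxooctadecan-2-yl acetate | CC(=O)O[C@@H](C)CCCCCCCCCCCCCCC(=O)CO
F4 | step 4 | (2S)-16-(oxiran-2-yl)hexadecan-2-yl acetate | CC(=O)O[C@@H](C)CCCCCCCCCCCCCCC1CO1
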